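## Analysis of the target

Target 22 is a 2,3,4-trisubstituted oxolane of the 7,9'-epoxylignan type: O1, C2 with the 3,4,5-trimethoxyphenyl ring, C3 with CH2OH, C4 with the (3,4-dimethoxyphenyl)hydroxymethyl group, and C5 as an unsubstituted CH2. It has four stereocenters, C2 (R), C3 (S), C4 (R) and the exocyclic carbinol (S). The ring substituents are all-trans (2,3-trans and 3,4-trans, so the C2 aryl group and the C4 side chain share a face), which is also the thermodynamically preferred arrangement. The carbinol has the configuration that hydride addition to the C4 aryl ketone should give when it attacks anti to the more branched ring neighbour C3 (Felkin–Anh sense), so substrate and catalyst control can be made to agree. Sensitive points are the two electron-rich arenes (ozone, strong electrophiles), the benzylic C2–O1 bond and the benzylic secondary alcohol (both ionize under acid), and C3 and C4 whenever they are alpha to a carbonyl group. The difficulty is absolute control of three contiguous ring centers and one outside the ring in a molecule with two different aryl groups and no symmetry. The strategy rests on the C4–C5–O1 segment: C4 carries a carbon that can be raised to the acyl level and is bonded to the ring CH2 next to O1. A Wolff ring contraction of a 4-diazo-oxan-3-one leaves exactly this pattern: the diazo carbon becomes C4, the carbonyl carbon becomes the exocyclic acyl carbon and the migrating O–CH2 becomes C5.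

## Retrosynthetic reasoning

**C3–CH2OH back to a vinyl group.** The primary alcohol of 22 is taken back through aldehyde 21 to the vinyl group of alcohol 19; the terminal alkene carbon is the one lost on cleavage. A vinyl group is inert to organomagnesium reagents, base and hydride, and it can be brought in as a carbon nucleophile. The forward steps must cleave a terminal alkene without touching the arenes and reduce the aldehyde before its alpha center can move.

**Carbinol C–H back to the ketone.** Cutting the carbinol C–H bond of 19 gives aryl ketone 18. The exocyclic stereocenter becomes a reduction problem in which the ring (attack anti to the branched neighbour) and a chiral transfer-hydrogenation catalyst point the same way.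

**Aryl–carbonyl bond.** The bond between the carbonyl carbon of 18 and the dimethoxyphenyl ring is cut, giving Weinreb amide 15 and the Grignard reagent 17 made from bromide 16. Cutting here, and not between the carbonyl and the ring, leaves exactly one acyl carbon on the ring, which is what a trapped ketene provides.

**Ring contraction.** In 15 the bond between the amide-bearing ring carbon and the ring CH2–O is cut and that CH2 is reattached to the acyl carbon. This leads through ketene 13 to the six-membered diazo ketone 12. The two existing ring stereocenters, the ring oxygen and the aryl group are not involved, and only one group can migrate. The forward step must lose nitrogen with migration, trap the ketene with an N–H nucleophile, and bring the new center trans to the vinyl group (through the cis amide 14 if that forms first).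

**Diazo group and vinyl group from one enone.** The diazo group of 12 is traced to trifluoroacetyl ketone 11, then to lithium enolate 10 and silyl enol ether 9, and 9 to enone 8 by removing the vinyl group from C5 (oxane numbering). One conjugate addition does two jobs: it places the vinyl group anti to the C6 aryl group, and it produces the enolate on the C4 side only. The diazo group therefore cannot end up at C2.

**Enone ring by metathesis.** The C4=C5 double bond of 8 is cut to give the acyclic dienone 7. The ring oxygen and the stereocenter are already in the chain, so the closure creates no stereochemistry.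

**Chain assembly.** The acyl–vinyl bond of 7 is cut to give Weinreb amide 6 (formed via acyl imidazole 5), and the O–CH2 bond of acid 4 is cut to give allylic alcohol 2 and bromoacetic acid 3. The ether is made at the carboxylate stage, where base cannot trigger a [2,3]-shift of the allyloxy-acetyl unit.

**The first stereocenter.** The vinyl–carbinol bond of 2 is cut to give 3,4,5-trimethoxybenzaldehyde 1. An enantioselective vinyl addition sets the one center from which the ring centers follow by relative control.

## Alternatives that were turned down

**Alternative 1:** Cutting O1–C2 and C3–C4 leads to the arylidene malonate A1 and racemic vinylethylene carbonate A2. In the forward step, zerovalent palladium with a chiral phosphoramidite ligand ionizes A2 decarboxylatively to an allyl complex that carries an alkoxide. The alkoxide adds to A1, and the malonate carbanion closes on the internal allyl carbon to give the 2,4-cis diester A3.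
- For it: two ring bonds and two stereocenters form in one catalytic enantioselective step from two simple partners, with the absolute configuration set by a ligand. On step count to the ring it is clearly stronger than the chosen route.
- Against it: the substituents of A3 are at the wrong oxidation levels for this target. C3 arrives as a geminal diester, which needs a hot dealkoxycarbonylation and a reduction. C4 arrives with the vinyl group, which must become the aryl carbinol by cleavage to an epimerizable, beta-alkoxy aldehyde and aryl addition. Felkin-type attack by the aryl nucleophile on that aldehyde would give the carbinol epimer opposite to the one from hydride addition to the aryl ketone, so an oxidation and reduction would follow. The oxa-Michael step is also reversible and the trimethoxybenzylidene acceptor is weak, which puts the selectivities at risk.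
- Comparison: the chosen contraction puts the acyl carbon on C4 and the vinyl group on C3, where each is needed, so every step after the ring is productive. It pays for this with a longer, but entirely standard, sequence before the ring.

**Alternative 2:** Cutting O1–C2 with C5 at the carboxyl level leads to the trans donor–acceptor cyclopropane A4. Wet acid opens the bond between the aryl-bearing carbon and the diester carbon, an ester oxygen captures the benzylic cation, and the all-trans lactone A5 results.
- For it: no diazo compound and no photochemistry (stronger on safety and scale), the all-trans arrangement arises under thermodynamic control, C4 already carries an acyl group, and the C3 carbon is already at the alcohol level, so no oxidative cleavage is needed.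
- Against it: ionization erases C2, so the absolute configuration rests entirely on the silyloxymethyl-bearing carbon of an enantioenriched trisubstituted cyclopropane, which needs its own asymmetric synthesis. C5 arrives as a lactone carbonyl that must be reduced to CH2 in the presence of the C4 ester needed for the aryl ketone. The two carbonyls flank the same acidic C4–H, and the lactone-to-ether reduction passes through an oxocarbenium ion next to ionizable benzylic positions.
- Comparison: in the chosen route C5 is a CH2 from the start, because it is the migrating carbon, and C2 is never ionized.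

**Alternative 3:** Cutting C2–C3 leads to the diazo ester A6, a 3,4,5-trimethoxybenzyl ether. A dirhodium tetracarboxylate Rh2(O2CR)4, achiral or chiral, would generate the carbenoid at C3, which inserts into the benzylic ether C–H bond to give the oxolane ester A7.
- For it: it is the most convergent plan. The carbinol and C4 are set beforehand in an acyclic fragment, the benzylic alcohol stays protected throughout, and only ester reduction and desilylation remain after the ring. In endgame economy it is stronger than the chosen route.
- Against it: the carbenoid carbon has a beta hydrogen at C4, so a 1,2-hydride shift to the unsaturated ester competes directly with insertion. The insertion must create C2 and C3 together with the correct relation to C4 in a flexible chain, where catalyst and substrate may be mismatched. The diazo ester must be installed next to a branched center, which requires prior activation of the ester, and the acyclic precursor needs a stereoselective aldol-type construction of its own.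
- Comparison: the chosen route gives up convergence, but each ring center is set by a single, well-understood element (anti conjugate addition, thermodynamic equilibration), and the one center formed in the key step can be corrected afterwards.

Key step: step 9

Remark on the chemistry: protonation of the amide enol in step 9 is assumed to favour the 3,4-cis amide 14 kinetically, so an equilibration is built into that step. Atom numbers in the text follow the oxane ring for compounds 8 to 12 and the target's oxolane numbering for the five-membered compounds; the systematic names use their own locants.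

## Route

Step 1
Reactants: 1 3,4,5-trimethoxybenzaldehyde
Product: 2 (R)-1-(3,4,5-trimethoxyphenyl)prop-2-en-1-ol
Conditions: Zn(CH=CH2)2 (1.5 equiv, salt-free stock solution), (+)-MIB [(2R)-3-exo-morpholinoisoborneol] (10 mol %), toluene/hexane, −30 → 0 °C; aq. NH4Cl
Reagents that add atoms: divinylzinc, C=C[Zn]C=C
Why: Amino-alcohol-catalysed addition of a diorganozinc to an aryl aldehyde; the (2R)-configured ligand–zinc chelate should deliver the vinyl group to the Re face, which gives the R carbinol (O > aryl > vinyl), by analogy with the Si-face delivery known for the antipodal ligand.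

Step 2
Reactants: 2 (R)-1-(3,4,5-trimethoxyphenyl)prop-2-en-1-ol; 3 bromoacetic acid
Product: 4 (R)-2-{[1-(3,4,5-trimethoxyphenyl)prop-2-en-1-yl]oxy}acetic acid
Conditions: NaH (3 equiv), THF, 0 °C → rt; cold 1 M HCl to pH 3
Reagents that add atoms: none
Why: Williamson etherification of the sodium alkoxide with sodium bromoacetate; the product is a carboxylate, which is not deprotonated further, so the [2,3]-Wittig shift open to allyloxy-acetic esters and amides under base cannot start, and the carbinol center is untouched.

Step 3
Reactants: 4 (R)-2-{[1-(3,4,5-trimethoxyphenyl)prop-2-en-1-yl]oxy}acetic acid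
Product: 6 (R)-N-methoxy-N-methyl-2-{[1-(3,4,5-trimethoxyphenyl)prop-2-en-1-yl]oxy}acetamide, via acyl imidazole 5 (not isolated)
Conditions: CDI (1.1 equiv), CH2Cl2, 0 °C → rt; MeNHOMe·HCl (1.3 equiv), rt
Reagents that add atoms: N,O-dimethylhydroxylamine hydrochloride, CNOC.Cl; 1,1'-carbonyldiimidazole, O=C(n1ccnc1)n1ccnc1 (imidazolyl group of 5 only)
Why: Weinreb amide formation through the acyl imidazole; the medium stays near neutral, which protects the acid-labile benzylic allylic ether.

Step 4
Reactants: 6 (R)-N-methoxy-N-methyl-2-{[1-(3,4,5-trimethoxyphenyl)prop-2-en-1-yl]oxy}acetamide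
Product: 7 (R)-1-{[1-(3,4,5-trimethoxyphenyl)prop-2-en-1-yl]oxy}but-3-en-2-one
Conditions: vinylMgBr (1.5 equiv), THF, −78 → 0 °C; transfer into cold 1 M HCl
Reagents that add atoms: vinylmagnesium bromide, C=C[Mg]Br
Why: Grignard addition to a Weinreb amide stops at the magnesium chelate, so the vinyl ketone is released only on quench; the inverse acidic quench protonates the liberated hydroxylamine before it can add to the enone.

Step 5
Reactants: 7 (R)-1-{[1-(3,4,5-trimethoxyphenyl)prop-2-en-1-yl]oxy}but-3-en-2-one
Product: 8 (6R)-6-(3,4,5-trimethoxyphenyl)-2H-pyran-3(6H)-one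
Conditions: second-generation Grubbs catalyst (H2IMes)(PCy3)Cl2Ru=CHPh (5 mol %), CH2Cl2 (0.01 M), 40 °C
Reagents that add atoms: none
Why: Ring-closing metathesis; the catalyst should load on the allylic ether alkene and close onto the enone alkene to give the six-membered enone, and the stereocenter does not take part.

Step 6
Reactants: 8 (6R)-6-(3,4,5-trimethoxyphenyl)-2H-pyran-3(6H)-one
Product: 9 trimethyl{[(5R,6R)-6-(3,4,5-trimethoxyphenyl)-5-vinyl-5,6-dihydro-2H-pyran-3-yl]oxy}silane
Conditions: vinylMgBr (1.5 equiv), CuBr·SMe2 (0.2 equiv), Me3SiCl (2.5 equiv), THF, −78 °C; Et3N, pentane, cold aq. NaHCO3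
Reagents that add atoms: vinylmagnesium bromide, C=C[Mg]Br; chlorotrimethylsilane, C[Si](C)(C)Cl
Why: Copper-catalysed conjugate addition with silyl trapping; the vinyl group should enter C5 anti to the aryl group on the neighbouring C6, as with 4-substituted cyclohexenones, which sets the trans relation. The enolate is fixed as the C3–C4 silyl enol ether, which defines the site of the later diazo group.

Step 7
Reactants: 9 trimethyl{[(5R,6R)-6-(3,4,5-trimethoxyphenyl)-5-vinyl-5,6-dihydro-2H-pyran-3-yl]oxy}silane
Product: 11 2,2,2-trifluoro-1-[(5R,6R)-3-hydroxy-6-(3,4,5-trimethoxyphenyl)-5-vinyl-5,6-dihydro-2H-pyran-4-yl]ethan-1-one (enol form of the 4-trifluoroacetyl oxan-3-one), via lithium enolate 10 (not isolated)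
Conditions: MeLi (1.05 equiv), THF, 0 °C; −78 °C, CF3CO2CH2CF3 (1.3 equiv); cold 5% HCl; used crude
Reagents that add atoms: 2,2,2-trifluoroethyl trifluoroacetate, O=C(OCC(F)(F)F)C(F)(F)F; methyllithium, [Li]C (lithium of 10 only)
Why: Methyllithium cleaves the O–Si bond to give the regiodefined lithium enolate without equilibration, and Claisen-type C-acylation by the activated trifluoroacetate places the activating group at C4; C5 and C6 are not acidic positions and stay as set.

Step 8
Reactants: 11 2,2,2-trifluoro-1-[(5R,6R)-3-hydroxy-6-(3,4,5-trimethoxyphenyl)-5-vinyl-5,6-dihydro-2H-pyran-4-yl]ethan-1-one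
Product: 12 (5R,6R)-4-diazo-6-(3,4,5-trimethoxyphenyl)-5-vinyloxan-3-one
Conditions: 4-acetamidobenzenesulfonyl azide (1.5 equiv), Et3N (1.5 equiv), H2O (1 equiv), MeCN, rt
Reagents that add atoms: 4-acetamidobenzenesulfonyl azide, CC(=O)Nc1ccc(cc1)S(=O)(=O)N=[N+]=[N-]
Why: Detrifluoroacetylative diazo transfer; the diketonate attacks the sulfonyl azide and the adduct fragments with transfer of the trifluoroacetyl group to the sulfonamide nitrogen, so the diazo group ends up at C4 only.

Step 9
Reactants: 12 (5R,6R)-4-diazo-6-(3,4,5-trimethoxyphenyl)-5-vinyloxan-3-one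
Product: 15 (3R,4R,5R)-N-methoxy-N-methyl-5-(3,4,5-trimethoxyphenyl)-4-vinyloxolane-3-carboxamide, via ketene 13 (not isolated), via cis amide 14 (not isolated)
Conditions: hν (365 nm, or Hg lamp through Pyrex), MeNHOMe (5 equiv), THF (0.02 M), 0 °C; evaporate; t-BuOK (0.3 equiv), t-BuOH/THF, 0 °C → rt; aq. NH4Cl
Reagents that add atoms: N,O-dimethylhydroxylamine, CNOC
Why: This is a photochemical Wolff rearrangement with ring contraction, the closest known type being the contraction of cyclic 2-diazo ketones, oxacyclic ones included, to the derivative of the next smaller ring acid. The ring holds the diazo and carbonyl groups s-cis, so excitation should expel N2 in concert with the 1,2-shift of C2, the ring CH2–O carbon and the only group on the carbonyl carbon that can migrate, from C3 to C4; a carbene–oxirene detour would give the same ketene 13 because the two carbons only exchange roles. The five-membered ring is therefore closed by this [1,2]-shift (the C2–C4 bond forms as C2–C3 breaks) and not by an exo or endo attack along a chain, so O1, C6 and C5 with their trans aryl and vinyl groups are spectators. The amine adds to the ketene carbonyl and the amide enol is protonated on carbon, which creates the one new stereocenter, the amide-bearing ring carbon; delivery of the proton anti to the adjacent vinyl group should favour the cis amide 14. The center is therefore set by thermodynamics: an alkoxide (an amine base is too weak for an amide alpha hydrogen) should equilibrate 14 to the all-trans amide 15, in which the amide group avoids the vinyl group. The amide enolate should not open the ring, because its pi system is close to orthogonal to the adjacent ring C–O bond, the reverse of a 5-endo-trig closure. The selectivities needed are rearrangement over a 1,2-hydrogen shift from C5 and over N–H insertion, which the concerted s-cis pathway secures, and an unambiguous migrating group, which the substrate secures by offering only one.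

Step 10
Reactants: 15 (3R,4R,5R)-N-methoxy-N-methyl-5-(3,4,5-trimethoxyphenyl)-4-vinyloxolane-3-carboxamide; 16 4-bromo-1,2-dimethoxybenzene
Product: 18 (3,4-dimethoxyphenyl)[(3R,4R,5R)-5-(3,4,5-trimethoxyphenyl)-4-vinyloxolan-3-yl]methanone, via arylmagnesium bromide 17 (not isolated)
Conditions: 16 (1.6 equiv), Mg, THF, 50 °C; then 15, THF, 0 °C; aq. NH4Cl
Reagents that add atoms: magnesium, [Mg] (in 17 only)
Why: Grignard formation and acylation by the Weinreb amide, whose chelated tetrahedral adduct prevents a second addition; the alpha center is already in its thermodynamic all-trans arrangement.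

Step 11
Reactants: 18 (3,4-dimethoxyphenyl)[(3R,4R,5R)-5-(3,4,5-trimethoxyphenyl)-4-vinyloxolan-3-yl]methanone
Product: 19 (S)-(3,4-dimethoxyphenyl)[(3R,4R,5R)-5-(3,4,5-trimethoxyphenyl)-4-vinyloxolan-3-yl]methanol
Conditions: RuCl(p-cymene)[(S,S)-TsDPEN] (2 mol %), HCO2H/Et3N (5:2), CH2Cl2, 35 °C
Reagents that add atoms: none
Why: Asymmetric transfer hydrogenation of an aryl ketone; the (S,S) catalyst should give the S carbinol (aryl against alkyl, as with acetophenone), and this is also the Felkin–Anh face, anti to the branched ring carbon that bears the vinyl group, so catalyst and substrate reinforce each other. The isolated vinyl group is not reduced.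

Step 12
Reactants: 19 (S)-(3,4-dimethoxyphenyl)[(3R,4R,5R)-5-(3,4,5-trimethoxyphenyl)-4-vinyloxolan-3-yl]methanol
Product: 21 (2R,3R,4R)-4-[(S)-(3,4-dimethoxyphenyl)(hydroxy)methyl]-2-(3,4,5-trimethoxyphenyl)oxolane-3-carbaldehyde, via diol 20 (not isolated)
Conditions: OsO4 (2 mol %), NaIO4 (4 equiv), 2,6-lutidine (2 equiv), dioxane/H2O (3:1), rt; used crude
Reagents that add atoms: osmium tetroxide, O=[Os](=O)(=O)=O; sodium periodate, [Na+].[O-]I(=O)(=O)=O
Why: Lemieux–Johnson cleavage, that is catalytic dihydroxylation of the terminal alkene and periodate cleavage of the diol; the lutidine buffer should suppress alpha epimerization, and the electron-rich arenes, which ozone would attack, are left alone.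

Step 13
Reactants: 21 (2R,3R,4R)-4-[(S)-(3,4-dimethoxyphenyl)(hydroxy)methyl]-2-(3,4,5-trimethoxyphenyl)oxolane-3-carbaldehyde
Product: 22 (S)-(3,4-dimethoxyphenyl)[(3R,4S,5R)-4-(hydroxymethyl)-5-(3,4,5-trimethoxyphenyl)oxolan-3-yl]methanol
Conditions: NaBH4 (1.5 equiv), MeOH, 0 °C
Reagents that add atoms: none
Why: Borohydride reduction of the aldehyde to the primary alcohol, run at once on the crude aldehyde so that its alpha center has no time to epimerize.

## Compound list

1 | 3,4,5-trimethoxybenzaldehyde | COc1cc(C=O)cc(OC)c1OC | starting material
2 | (R)-1-(3,4,5-trimethoxyphenyl)prop-2-en-1-ol | C=C[C@@H](O)c1cc(OC)c(OC)c(OC)c1 | intermediate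
3 | bromoacetic acid | OC(=O)CBr | starting material
4 | (R)-2-{[1-(3,4,5-trimethoxyphenyl)prop-2-en-1-yl]oxy}acetic acid | C=C[C@@H](OCC(=O)O)c1cc(OC)c(OC)c(OC)c1 | intermediate
5 | (R)-1-(1H-imidazol-1-yl)-2-{[1-(3,4,5-trimethoxyphenyl)prop-2-en-1-yl]oxy}ethan-1-one (acyl imidazole) | C=C[C@@H](OCC(=O)n1ccnc1)c1cc(OC)c(OC)c(OC)c1 | intermediate (not isolated)
6 | (R)-N-methoxy-N-methyl-2-{[1-(3,4,5-trimethoxyphenyl)prop-2-en-1-yl]oxy}acetamide | C=C[C@@H](OCC(=O)N(C)OC)c1cc(OC)c(OC)c(OC)c1 | intermediate
7 | (R)-1-{[1-(3,4,5-trimethoxyphenyl)prop-2-en-1-yl]oxy}but-3-en-2-one | C=C[C@@H](OCC(=O)C=C)c1cc(OC)c(OC)c(OC)c1 | intermediate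
8 | (6R)-6-(3,4,5-trimethoxyphenyl)-2H-pyran-3(6H)-one | O=C1CO[C@@H](c2cc(OC)c(OC)c(OC)c2)C=C1 | intermediate
9 | trimethyl{[(5R,6R)-6-(3,4,5-trimethoxyphenyl)-5-vinyl-5,6-dihydro-2H-pyran-3-yl]oxy}silane | C[Si](C)(C)OC1=C[C@@H](C=C)[C@H](c2cc(OC)c(OC)c(OC)c2)OC1 | intermediate
10 | lithium (5R,6R)-6-(3,4,5-trimethoxyphenyl)-5-vinyl-5,6-dihydro-2H-pyran-3-olate | [Li+].[O-]C1=C[C@@H](C=C)[C@H](c2cc(OC)c(OC)c(OC)c2)OC1 | intermediate (not isolated)
11 | 2,2,2-trifluoro-1-[(5R,6R)-3-hydroxy-6-(3,4,5-trimethoxyphenyl)-5-vinyl-5,6-dihydro-2H-pyran-4-yl]ethan-1-one (enol form of the 4-trifluoroacetyl oxan-3-one) | OC1=C(C(=O)C(F)(F)F)[C@@H](C=C)[C@H](c2cc(OC)c(OC)c(OC)c2)OC1 | intermediate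
12 | (5R,6R)-4-diazo-6-(3,4,5-trimethoxyphenyl)-5-vinyloxan-3-one | O=C1CO[C@@H](c2cc(OC)c(OC)c(OC)c2)[C@H](C=C)C1=[N+]=[N-] | intermediate
13 | [(4R,5R)-5-(3,4,5-trimethoxyphenyl)-4-vinyloxolan-3-ylidene]methanone (ketene) | O=C=C1CO[C@@H](c2cc(OC)c(OC)c(OC)c2)[C@@H]1C=C | intermediate (not isolated)
14 | (3S,4R,5R)-N-methoxy-N-methyl-5-(3,4,5-trimethoxyphenyl)-4-vinyloxolane-3-carboxamide (3,4-cis) | CON(C)C(=O)[C@@H]1CO[C@@H](c2cc(OC)c(OC)c(OC)c2)[C@@H]1C=C | intermediate (not isolated)
15 | (3R,4R,5R)-N-methoxy-N-methyl-5-(3,4,5-trimethoxyphenyl)-4-vinyloxolane-3-carboxamide (all-trans) | CON(C)C(=O)[C@H]1CO[C@@H](c2cc(OC)c(OC)c(OC)c2)[C@@H]1C=C | intermediate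
16 | 4-bromo-1,2-dimethoxybenzene | COc1ccc(Br)cc1OC | starting material
17 | (3,4-dimethoxyphenyl)magnesium bromide | COc1ccc([Mg]Br)cc1OC | intermediate (not isolated)
18 | (3,4-dimethoxyphenyl)[(3R,4R,5R)-5-(3,4,5-trimethoxyphenyl)-4-vinyloxolan-3-yl]methanone | COc1ccc(C(=O)[C@H]2CO[C@@H](c3cc(OC)c(OC)c(OC)c3)[C@@H]2C=C)cc1OC | intermediate
19 | (S)-(3,4-dimethoxyphenyl)[(3R,4R,5R)-5-(3,4,5-trimethoxyphenyl)-4-vinyloxolan-3-yl]methanol | COc1ccc([C@@H](O)[C@H]2CO[C@@H](c3cc(OC)c(OC)c(OC)c3)[C@@H]2C=C)cc1OC | intermediate
20 | 1-{4-[(S)-(3,4-dimethoxyphenyl)(hydroxy)methyl]-2-(3,4,5-trimethoxyphenyl)oxolan-3-yl}ethane-1,2-diol, ring configured as in 19, both epimers at the new carbinol | COc1ccc([C@@H](O)[C@H]2CO[C@@H](c3cc(OC)c(OC)c(OC)c3)[C@@H]2C(O)CO)cc1OC | intermediate (not isolated)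
21 | (2R,3R,4R)-4-[(S)-(3,4-dimethoxyphenyl)(hydroxy)methyl]-2-(3,4,5-trimethoxyphenyl)oxolane-3-carbaldehyde | COc1ccc([C@@H](O)[C@H]2CO[C@@H](c3cc(OC)c(OC)c(OC)c3)[C@@H]2C=O)cc1OC | intermediate
22 | (S)-(3,4-dimethoxyphenyl)[(3R,4S,5R)-4-(hydroxymethyl)-5-(3,4,5-trimethoxyphenyl)oxolan-3-yl]methanol | COc1ccc([C@@H](O)[C@H]2CO[C@@H](c3cc(OC)c(OC)c(OC)c3)[C@@H]2CO)cc1OC | target

## Step count and weak points

Total: 13 steps. Longest linear sequence: 13 steps, from 1 to 22; the Grignard reagent 17 is made from 16 within step 10.

**Step 9 (key step).** The excited diazo ketone or the carbene may be intercepted by the N–H amine (N–H insertion, quenching), or a 1,2-hydrogen shift from C5 may compete with the rearrangement. The alkoxide equilibration of the weakly acidic amide may also stay incomplete or, if forced, lead to loss of formaldehyde from the N-methoxy group. Fallback: starting from 12, irradiation in methanol makes the solvent the ketene trap. NaOMe added to the same flask should equilibrate the ester, which epimerizes far more easily than an amide, to the all-trans methyl ester methyl (3R,4R,5R)-5-(3,4,5-trimethoxyphenyl)-4-vinyloxolane-3-carboxylate F1. Aminolysis of F1 with MeNHOMe·HCl and i-PrMgCl in THF at −20 °C returns the route to 15.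

**Step 1.** Facial selectivity may be poor, because the uncatalysed addition of the reactive vinylzinc reagent competes with the ligand-accelerated one, and the electron-rich aldehyde is slow. Fallback: starting from 1, vinylmagnesium bromide gives racemic 1-(3,4,5-trimethoxyphenyl)prop-2-en-1-ol F2. Kinetic resolution with Candida antarctica lipase B and vinyl acetate should acylate the R enantiomer, in line with the usual preference of this lipase for secondary alcohols, to give (R)-1-(3,4,5-trimethoxyphenyl)prop-2-en-1-yl acetate F3. After separation from the unreacted S alcohol, K2CO3 in methanol cleaves F3 and the route is rejoined at 2.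

**Step 7.** The hindered enolate, next to the vinyl-bearing carbon, may be acylated on oxygen, or proton transfer from the acidic product may quench it before acylation is complete. Fallback: starting from 9, nitrosation of the silyl enol ether with NOCl in CH2Cl2 at −20 °C gives, regiospecifically, (5R,6R)-4-(hydroxyimino)-6-(3,4,5-trimethoxyphenyl)-5-vinyloxan-3-one F4. A Forster reaction of F4 with chloramine (NH2Cl from NaOCl and aqueous NH3) converts the oxime into the diazo group, and the route is rejoined at 12.

**Step 11.** Hydride transfer may be slow or poorly selective, because the ketone is alpha-branched and electron-rich, which can make it a poor fit for the catalyst. Fallback: starting from 18, the stereocontrol is handed to the substrate alone: Li[HB(s-Bu)3] in THF at −78 °C should attack anti to the branched ring carbon (Felkin–Anh) and give 19 directly, with no new intermediate.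

**Step 12.** The aldehyde may epimerize at its alpha carbon, driven by closure of the then cis-disposed carbinol onto the aldehyde as a bicyclic lactol. Fallback: starting from 19, the carbinol is silylated (t-BuMe2SiOTf, 2,6-lutidine) to tert-butyl{(S)-(3,4-dimethoxyphenyl)[(3R,4R,5R)-5-(3,4,5-trimethoxyphenyl)-4-vinyloxolan-3-yl]methoxy}dimethylsilane F5. The same cleavage then gives (2R,3R,4R)-4-[(S)-(tert-butyldimethylsilyloxy)(3,4-dimethoxyphenyl)methyl]-2-(3,4,5-trimethoxyphenyl)oxolane-3-carbaldehyde F6, which has no free hydroxyl to form a lactol. NaBH4 gives [(2R,3S,4R)-4-[(S)-(tert-butyldimethylsilyloxy)(3,4-dimethoxyphenyl)methyl]-2-(3,4,5-trimethoxyphenyl)oxolan-3-yl]methanol F7, and Bu4NF in THF returns the route to 22.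

## Further compounds

F1 | step 9 | methyl (3R,4R,5R)-5-(3,4,5-trimethoxyphenyl)-4-vinyloxolane-3-carboxylate | COC(=O)[C@H]1CO[C@@H](c2cc(OC)c(OC)c(OC)c2)[C@@H]1C=C
F2 | step 1 | racemic 1-(3,4,5-trimethoxyphenyl)prop-2-en-1-ol | C=CC(O)c1cc(OC)c(OC)c(OC)c1
F3 | step 1 | (R)-1-(3,4,5-trimethoxyphenyl)prop-2-en-1-yl acetate | C=C[C@@H](OC(C)=O)c1cc(OC)c(OC)c(OC)c1
F4 | step 7 | (5R,6R)-4-(hydroxyimino)-6-(3,4,5-trimethoxyphenyl)-5-vinyloxan-3-one | O=C1CO[C@@H](c2cc(OC)c(OC)c(OC)c2)[C@H](C=C)C1=NO
F0 | step 11 | none | none
F5 | step 12 | tert-butyl{(S)-(3,4-dimethoxyphenyl)[(3R,4R,5R)-5-(3,4,5-trimethoxyphenyl)-4-vinyloxolan-3-yl]methoxy}dimethylsilane | COc1ccc([C@@H](O[Si](C)(C)C(C)(C)C)[C@H]2CO[C@@H](c3cc(OC)c(OC)c(OC)c3)[C@@H]2C=C)cc1OC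
F6 | step 12 | (2R,3R,4R)-4-[(S)-(tert-butyldimethylsilyloxy)(3,4-dimethoxyphenyl)methyl]-2-(3,4,5-trimethoxyphenyl)oxolane-3-carbaldehyde | COc1ccc([C@@H](O[Si](C)(C)C(C)(C)C)[C@H]2CO[C@@H](c3cc(OC)c(OC)c(OC)c3)[C@@H]2C=O)cc1OC
F7 | step 12 | [(2R,3S,4R)-4-[(S)-(tert-butyldimethylsilyloxy)(3,4-dimethoxyphenyl)methyl]-2-(3,4,5-trimethoxyphenyl)oxolan-3-yl]methanol | COc1ccc([C@@H](O[Si](C)(C)C(C)(C)C)[C@H]2CO[C@@H](c3cc(OC)c(OC)c(OC)c3)[C@@H]2CO)cc1OC
A1 | alternative 1 | dimethyl 2-(3,4,5-trimethoxybenzylidene)malonate | COC(=O)C(=Cc1cc(OC)c(OC)c(OC)c1)C(=O)OC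
A2 | alternative 1 | 4-vinyl-1,3-dioxolan-2-one (vinylethylene carbonate), racemic | C=CC1COC(=O)O1
A3 | alternative 1 | dimethyl 2,4-cis-2-(3,4,5-trimethoxyphenyl)-4-vinyloxolane-3,3-dicarboxylate | C=C[C@H]1CO[C@@H](c2cc(OC)c(OC)c(OC)c2)C1(C(=O)OC)C(=O)OC
A4 | alternative 2 | diethyl trans-2-[(tert-butyldiphenylsilyloxy)methyl]-3-(3,4,5-trimethoxyphenyl)cyclopropane-1,1-dicarboxylate | CCOC(=O)C1(C(=O)OCC)[C@@H](c2cc(OC)c(OC)c(OC)c2)[C@@H]1CO[Si](c1ccccc1)(c1ccccc1)C(C)(C)C
A5 | alternative 2 | ethyl all-trans 4-[(tert-butyldiphenylsilyloxy)methyl]-2-oxo-5-(3,4,5-trimethoxyphenyl)oxolane-3-carboxylate | CCOC(=O)[C@H]1C(=O)O[C@@H](c2cc(OC)c(OC)c(OC)c2)[C@@H]1CO[Si](c1ccccc1)(c1ccccc1)C(C)(C)C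
A6 | alternative 3 | tert-butyl 4-(tert-butyldimethylsilyloxy)-2-diazo-4-(3,4-dimethoxyphenyl)-3-{[(3,4,5-trimethoxybenzyl)oxy]methyl}butanoate | COc1ccc([C@@H](O[Si](C)(C)C(C)(C)C)[C@@H](COCc2cc(OC)c(OC)c(OC)c2)C(=[N+]=[N-])C(=O)OC(C)(C)C)cc1OC
A7 | alternative 3 | tert-butyl all-trans 4-[(tert-butyldimethylsilyloxy)(3,4-dimethoxyphenyl)methyl]-2-(3,4,5-trimethoxyphenyl)oxolane-3-carboxylate | COc1ccc([C@@H](O[Si](C)(C)C(C)(C)C)[C@H]2CO[C@@H](c3cc(OC)c(OC)c(OC)c3)[C@@H]2C(=O)OC(C)(C)C)cc1OC
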